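## Analysis of the target

The target (29) is a tetralin. Its benzene ring (ring A: C4a, C5–C8, C8a) is fused to a cyclohexane ring (ring B: C1–C4, C4a, C8a). C1 carries a secondary benzylic hydroxyl, C5 a methoxy group and C4 a 4-hydroxy-5-methoxynaphthalen-1-yl group. The two stereocentres C1 and C4 are both S and stand 1,4-cis on ring B, too far apart for one to steer the other directly. Both are benzylic (C4 doubly), so the C1–O bond is open to ionisation, elimination and hydrogenolysis, and the C4–H bond to epimerisation by strong base. The naphthol with its peri methoxy group is electron-rich and oxidisable, and its hydroxyl must stay distinguishable from the C5 oxygen, which ends as a methyl ether. The main obstacle is ring A: C5–O, C4a and C8a are contiguous and the C5 oxygen sits next to the bulky C4 substituent. A Friedel–Crafts closure of ring B would have to attack meta to that oxygen in the presence of a far more nucleophilic naphthalene. The route rests on one feature: the chain C4–C3–C2–C1 links C4a and C8a. If C4a≡C5 (oxygen on C5) and C8a≡C8 are alkynes on that chain, a [2+2+2] cyclotrimerisation with a two-carbon partner (C6–C7) makes ring A and ring B at once, with the substitution pattern fixed by the tether and both stereocentres set beforehand on an open chain.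

## Retrosynthetic reasoning

**29 ⇒ 28 ⇒ 27 (naphthyl O–benzyl, C5 O–methyl).** The naphthol oxygen is kept as a benzyl ether from the start, so that the only free phenol at the stage of 27 is the C5 hydroxyl of ring A. That phenol is methylated beside the untouched secondary alcohol (28), and hydrogenolysis then frees the naphthol (29). The forward steps have to methylate a hindered phenol selectively and cleave an aryl benzyl ether without touching the benzylic C1–O bond.

**27 ⇒ 25 (two O–Si bonds and the C8–Si bond).** The C5 oxygen leaves the key step as a silyl ether, and C8 leaves it carrying SiMe3. Fluoride cleaves both O–Si bonds. C8 is para to the freed phenol, and an aryl–silicon bond in that position is lost by ipso-protonation under very mild acid. The silyl group on C8 is therefore a protecting group that costs no separate step.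

**25 ⇒ 23 + 24 (C4a–C8a, C5–C6, C7–C8).** This is the key disconnection. Cutting these three bonds removes ring A and ring B together and leaves the open-chain 1,7-diyne 23 and acetylene 24. No other cut addresses the 1,2,3-pattern of ring A so directly: the tether decides that the oxygen-bearing alkyne carbon becomes C5 beside C4a. The forward reaction has to cross-trimerise 23 with 24 without touching the two propargylic stereocentres. The distal alkyne is kept C-silylated for two reasons. A free C≡C–H would be metalated and silylated when the ynol ether is made. A C–Si bond also cannot be expected to be cleaved selectively beside a silyl ynol ether, because fluoride or alkoxide would attack the O–Si bond as well (the ynolate is an excellent leaving group).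

**23 ⇒ 20 (C4–C4a and the triple bond C4a≡C5).** The silyl ynol ether is traced to the ethyl ester 20 by a one-carbon homologation through the ynolate. The ester carbonyl becomes C5 with its oxygen, the inserted carbon becomes C4a, and the C4 stereocentre migrates with retention. This puts the sensitive ynol ether into the last step before the key step.

**20 ⇒ 19 ⇒ 18 ⇒ 17 (C1–H, protecting group, auxiliary).** The C1 stereocentre is a propargylic carbinol and is taken back to the ynone 17, where a catalyst-controlled transfer hydrogenation sets it independently of the remote C4 centre. Silylation (19) and exchange of the auxiliary for an ethyl ester (20) follow.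

**17 ⇒ 10 + 15 (C3–C4).** Cutting C3–C4 gives the arylacetyl imide 10 and the enynone 15. A conjugate addition of the chelated titanium enolate of 10 forms this bond and sets C4 under auxiliary control. It also brings in C1 at the ketone oxidation level and the C8a≡C8 alkyne already capped with silicon.

**15 ⇒ 11 + 12; 10 ⇒ 7 + 8; 7 ⇒ 6 ⇒ 4 + 5; 4 ⇒ 3 ⇒ 2 ⇒ 1.** The enynone comes from acetylide addition of 11 to 12 and oxidation of 14. The imide comes from acid 7 and auxiliary 8. The arylacetic acid comes from cross-coupling of bromide 4 with the zinc ester enolate 5 and saponification of 6. Bromide 4 is reached from the diol 1 by monomethylation (2), bromination para to the free hydroxyl (3) and benzylation. Bromination is done on the free naphthol because only then are the two rings electronically different.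

## Alternatives that were turned down

**Alternative 1:** The naphthol is disconnected instead of the tetralin. Its bonds C1'–C8a' and C4'–C4a' are cut, so that the hydroxyl-bearing ring is made last from 3-methoxybenzyne A1 and the 2-siloxyfuran A2, which already carries the finished cis-tetralin on its C5. Forward, A1 (set free from an ortho-silyl aryl triflate with fluoride) would add across C2 and C5 of A2, and the bridged silyl ketal would collapse to the para-quinol A3. A reductive aromatisation would then give the naphthol.
- For it: aryne–furan cycloaddition is an established reaction type. The polarisation of a 3-alkoxyaryne should send the nucleophilic furan carbon to the aryne carbon remote from the methoxy group, which places the carbonyl of A3 peri to OMe as needed. The oxidisable naphthol appears only at the end. On precedent for the bond-forming event this alternative is stronger than the chosen one.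
- Against it: it leaves the real difficulty untouched. A2 must already contain ring A with its three contiguous substituents and both stereocentres, so the problem is only moved into the synthesis of A2. The furan carbon that bonds is flanked by a bulky secondary benzylic centre. The quinol oxygen must be erased afterwards by reduction beside a benzylic silyl ether.
- Comparison: the chosen route spends its key step on the ring A/ring B problem itself and needs no redox correction.

**Alternative 2:** The C4 methine is disconnected. C4–C4a and C3–C4 are cut, leaving an aryl iodide flanked by bromine and methoxy, the N-tosylhydrazone of the naphthaldehyde and a propargyl aldehyde acetal. Forward, zerovalent palladium with a chiral phosphine, a copper co-catalyst and an alkoxide base would go through oxidative addition, carbene formation, aryl migration (C4–C4a) and alkynyl reductive elimination (C3–C4) to give A4. No ring closes.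
- For it: it has the highest convergence and reaches the C4-substituted carbon chain in far fewer steps than the chosen route. On step economy up to that point it is stronger.
- Against it: a doubly ortho-substituted aryl group must migrate onto a carbene carbon that bears a peri-hindered naphthyl. Asymmetric induction in this migratory insertion to a diaryl(alkynyl)methane centre is not dependable. The C–Br bond must survive zerovalent palladium. Afterwards the alkyne must be saturated beside a benzyl ether and an aryl bromide, the acetal hydrolysed, and ring B closed by aryl–metal addition to the aldehyde, where the cis/trans outcome at C1 is left to a weakly biased transition state.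
- Comparison: the chosen route is longer, but C4 comes from a chelated auxiliary enolate and C1 from a catalyst-controlled reduction, and the ring closure creates no stereocentre.

**Alternative 3:** Ring B is disconnected as a [4+2] adduct. C1–C2 and C3–C4 are cut, leading to the ortho-(naphthylmethyl)benzaldehyde A5 and an acrylate ester. Forward, irradiation of A5 with a titanium alkoxide and a chiral diol would give the hydroxy-ortho-quinodimethane, which adds the acrylate to give the all-cis ester A6.
- For it: A5 is quickly made. Ring B and both required stereocentres form in one step, with the 1,4-cis relation built into an endo transition state. Photoenolisation/Diels–Alder is an established type for ortho-alkylbenzaldehydes. On step count to the tetralin core it is clearly stronger than the chosen route.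
- Against it: the hydrogen to be abstracted sits on a diarylmethane carbon flanked by formyl and methoxy, and the dienol carries a bulky naphthyl on its terminus, so the dienol geometry that decides the C1/C4 relation is uncertain. The alkoxynaphthalene absorbs in the same region as the aldehyde and can quench or divert the excited state. The ester on C2 serves only to activate the dienophile and must be removed later (saponification, radical decarboxylation) β to a free hydroxyl, where retro-aldol cleavage and elimination threaten.
- Comparison: the chosen strategy is longer, but it builds only atoms that stay and does not rest its stereocontrol on a photochemical step.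

Key step: step 14

Remark on the chemistry: reagent 5 is taken as its commercial THF solution, and the alkyne terminus that becomes C8 is carried as its C–SiMe3 derivative in 23 and 25.

## Route

Step 1
Reactants: 1 naphthalene-1,8-diol
Product: 2 8-methoxynaphthalen-1-ol
Conditions: MeI (1.05 equiv), K2CO3 (1.0 equiv), acetone, 50 °C
Reagents that add atoms: iodomethane, CI
Why: Williamson etherification; one equivalent of base forms only the hydrogen-bond-stabilised monoanion, and the remaining hydroxyl of 2 is tied to the peri methoxy oxygen and much less acidic, so alkylation should stop at the monoether.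

Step 2
Reactants: 2 8-methoxynaphthalen-1-ol
Product: 3 4-bromo-8-methoxynaphthalen-1-ol
Conditions: NBS (1.0 equiv), MeCN, −20 → 0 °C
Reagents that add atoms: N-bromosuccinimide, O=C1CCC(=O)N1Br
Why: Electrophilic aromatic bromination; the free hydroxyl is the stronger donor (reinforced by the O–H···OMe hydrogen bond) and directs to C4, para to it, and a polar solvent, low temperature and one equivalent should hold back ortho and double bromination.

Step 3
Reactants: 3 4-bromo-8-methoxynaphthalen-1-ol
Product: 4 1-(benzyloxy)-4-bromo-8-methoxynaphthalene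
Conditions: BnBr, K2CO3, DMF, 50 °C
Reagents that add atoms: benzyl bromide, BrCc1ccccc1
Why: Williamson benzylation of the naphthol; the benzyl ether marks this oxygen as the one that is freed last.

Step 4
Reactants: 4 1-(benzyloxy)-4-bromo-8-methoxynaphthalene; 5 (2-ethoxy-2-oxoethyl)zinc bromide
Product: 6 ethyl 2-[4-(benzyloxy)-5-methoxynaphthalen-1-yl]acetate
Conditions: Pd2(dba)3 (2 mol %), XPhos (8 mol %), THF, 60 °C
Reagents that add atoms: none
Why: Negishi coupling of a Reformatsky reagent (palladium-catalysed α-arylation of a zinc ester enolate); the neutral zinc enolate tolerates the ethers and cannot arylate twice.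

Step 5
Reactants: 6 ethyl 2-[4-(benzyloxy)-5-methoxynaphthalen-1-yl]acetate
Product: 7 2-[4-(benzyloxy)-5-methoxynaphthalen-1-yl]acetic acid
Conditions: LiOH, THF/MeOH/H2O, rt; then 1 M HCl
Reagents that add atoms: water, O
Why: Saponification of an unhindered ethyl ester; no stereocentre is present yet.

Step 6
Reactants: 7 2-[4-(benzyloxy)-5-methoxynaphthalen-1-yl]acetic acid; 8 (S)-4-benzyloxazolidin-2-one
Product: 10 (S)-4-benzyl-3-{2-[4-(benzyloxy)-5-methoxynaphthalen-1-yl]acetyl}oxazolidin-2-one, via mixed pivalic anhydride 9 (not isolated)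
Conditions: t-BuCOCl, Et3N, THF, −20 °C; then 8, LiCl, rt
Reagents that add atoms: none
Why: N-acylation of the oxazolidinone through the mixed anhydride; the hindered pivaloyl carbonyl is not attacked, so only the arylacetyl group is transferred.

Step 7
Reactants: 11 ethynyltrimethylsilane; 12 acrolein
Product: 14 5-(trimethylsilyl)pent-1-en-4-yn-3-ol (racemic), via lithium trimethylsilylacetylide 13 (not isolated)
Conditions: n-BuLi, THF, −78 °C; then 12
Reagents that add atoms: none
Why: 1,2-Addition of a lithium acetylide to an enal at low temperature; the stereocentre formed is destroyed in the next step.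

Step 8
Reactants: 14 5-(trimethylsilyl)pent-1-en-4-yn-3-ol
Product: 15 5-(trimethylsilyl)pent-1-en-4-yn-3-one
Conditions: MnO2, CH2Cl2, rt
Reagents that add atoms: none
Why: Manganese dioxide oxidation of a doubly activated (allylic and propargylic) alcohol under neutral heterogeneous conditions; the sensitive enynone is filtered and used at once.

Step 9
Reactants: 10 (S)-4-benzyl-3-{2-[4-(benzyloxy)-5-methoxynaphthalen-1-yl]acetyl}oxazolidin-2-one; 15 5-(trimethylsilyl)pent-1-en-4-yn-3-one
Product: 17 (S)-4-benzyl-3-{(2S)-2-[4-(benzyloxy)-5-methoxynaphthalen-1-yl]-5-oxo-7-(trimethylsilyl)hept-6-ynoyl}oxazolidin-2-one, via trichlorotitanium enolate 16 (not isolated)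
Conditions: TiCl4, i-Pr2NEt, CH2Cl2, 0 °C; then 15, −78 °C
Reagents that add atoms: none
Why: Auxiliary-controlled Michael addition of a chelated Z-titanium enolate; the benzyl group of the oxazolidinone shields one enolate face, so the enone should add from the open face and set C2 (the later C4) as S. The silyl cap blocks the alkyne terminus, leaving the vinyl carbon as the only acceptor site.

Step 10
Reactants: 17 (S)-4-benzyl-3-{(2S)-2-[4-(benzyloxy)-5-methoxynaphthalen-1-yl]-5-oxo-7-(trimethylsilyl)hept-6-ynoyl}oxazolidin-2-one
Product: 18 (S)-4-benzyl-3-{(2S,5S)-2-[4-(benzyloxy)-5-methoxynaphthalen-1-yl]-5-hydroxy-7-(trimethylsilyl)hept-6-ynoyl}oxazolidin-2-one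
Conditions: Ru(p-cymene)[(S,S)-TsNCHPhCHPhNH] (2 mol %), i-PrOH, rt
Reagents that add atoms: none
Why: Noyori asymmetric transfer hydrogenation of an alkynyl ketone; the (S,S)-catalyst distinguishes the alkynyl from the alkyl side and should deliver hydride to give the (S)-propargylic alcohol (the later C1) under reagent control, independent of the remote C2 centre. The base-free amido complex leaves the α-aryl imide unepimerised.

Step 11
Reactants: 18 (S)-4-benzyl-3-{(2S,5S)-2-[4-(benzyloxy)-5-methoxynaphthalen-1-yl]-5-hydroxy-7-(trimethylsilyl)hept-6-ynoyl}oxazolidin-2-one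
Product: 19 (S)-4-benzyl-3-{(2S,5S)-2-[4-(benzyloxy)-5-methoxynaphthalen-1-yl]-5-[(tert-butyldimethylsilyl)oxy]-7-(trimethylsilyl)hept-6-ynoyl}oxazolidin-2-one
Conditions: t-BuMe2SiOTf, 2,6-lutidine, CH2Cl2, −78 °C
Reagents that add atoms: tert-butyldimethylsilyl trifluoromethanesulfonate, CC(C)(C)[Si](C)(C)OS(=O)(=O)C(F)(F)F
Why: Silylation of the secondary alcohol with a silyl triflate and a hindered base; fast at low temperature, so the δ-hydroxy imide has no time to lactonise.

Step 12
Reactants: 19 (S)-4-benzyl-3-{(2S,5S)-2-[4-(benzyloxy)-5-methoxynaphthalen-1-yl]-5-[(tert-butyldimethylsilyl)oxy]-7-(trimethylsilyl)hept-6-ynoyl}oxazolidin-2-one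
Product: 20 ethyl (2S,5S)-2-[4-(benzyloxy)-5-methoxynaphthalen-1-yl]-5-[(tert-butyldimethylsilyl)oxy]-7-(trimethylsilyl)hept-6-ynoate
Conditions: Ti(OEt)4 (0.5 equiv), EtOH, 75 °C
Reagents that add atoms: ethanol, CCO
Why: Titanate-mediated transesterification of the N-acyl oxazolidinone; titanium bridges the two imide carbonyls and delivers ethoxide to the exocyclic acyl group. The medium is neither basic enough to epimerise the α-aryl centre nor nucleophilic enough to cleave the alkynyl or alkyl silyl groups, and auxiliary 8 is recovered.

Step 13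
Reactants: 20 ethyl (2S,5S)-2-[4-(benzyloxy)-5-methoxynaphthalen-1-yl]-5-[(tert-butyldimethylsilyl)oxy]-7-(trimethylsilyl)hept-6-ynoate
Product: 23 triisopropyl{[(3S,6S)-3-[4-(benzyloxy)-5-methoxynaphthalen-1-yl]-6-[(tert-butyldimethylsilyl)oxy]-8-(trimethylsilyl)octa-1,7-diyn-1-yl]oxy}silane, via dibromomethyl ketone 21 (not isolated), via lithium ynolate 22 (not isolated)
Conditions: 2,2,6,6-tetramethylpiperidine, n-BuLi, THF, 0 °C; CH2Br2, −78 °C; 20; LiN(SiMe3)2; n-BuLi, −78 → 0 °C; i-Pr3SiOTf, −78 °C
Reagents that add atoms: dibromomethane, BrCBr; triisopropylsilyl trifluoromethanesulfonate, CC(C)[Si](OS(=O)(=O)C(F)(F)F)(C(C)C)C(C)C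
Why: Kowalski ynolate formation and O-silylation; LiCHBr2 adds to the ester, the enolate of 21 undergoes bromine–lithium exchange, and the secondary carbon migrates to the carbenoid carbon with retention, giving 22, which the hindered silyl triflate traps on oxygen. The C–SiMe3 cap keeps the second alkyne from being metalated and silylated.

Step 14
Reactants: 23 triisopropyl{[(3S,6S)-3-[4-(benzyloxy)-5-methoxynaphthalen-1-yl]-6-[(tert-butyldimethylsilyl)oxy]-8-(trimethylsilyl)octa-1,7-diyn-1-yl]oxy}silane; 24 acetylene
Product: 25 tert-butyl{[(1S,4S)-4-[4-(benzyloxy)-5-methoxynaphthalen-1-yl]-5-[(triisopropylsilyl)oxy]-8-(trimethylsilyl)-1,2,3,4-tetrahydronaphthalen-1-yl]oxy}dimethylsilane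
Conditions: RhCl(PPh3)3 (10 mol %), HC≡CH (1 atm), toluene, 60 °C, 23 added slowly
Reagents that add atoms: none
Why: Proposed new method: a RhCl(PPh3)3-catalysed [2+2+2] cyclotrimerisation in which one diyne terminus is a silyl ynol ether; the closest known reaction type is the RhCl(PPh3)3- or CpCo(CO)2-catalysed crossed cyclotrimerisation of 1,6- and 1,7-diynes with alkynes, which tolerates ynamide and silyl termini on the diyne and alkoxyalkynes as the free partner. After loss of phosphine, monovalent rhodium binds both tethered alkynes and couples them oxidatively to a trivalent rhodacyclopentadiene; this forms C4a–C8a and closes ring B as a six-membered carbocycle across the four-carbon tether, with C5 (OSi) and C8 (SiMe3) on the metal. Acetylene 24 then inserts into a Rh–C bond, and reductive elimination forms C5–C6 and C7–C8, closing ring A as the benzene ring and returning monovalent rhodium. No stereocentre is formed; C1 and C4 are propargylic spectators in a neutral aprotic medium and should arrive unchanged. Regiochemistry is fixed by the tether, since the oxygen-bearing alkyne carbon can only become C5 next to C4a and the silylated one C8 next to C8a. The selectivity that is needed is crossed over homo-coupling: slow addition of 23 into acetylene-saturated toluene keeps the diyne dilute, and its two capped termini cannot form vinylidenes or head-to-tail dimers. The electron-rich ynol ether should bind the metal well, while the neutral chloride complex is too weak a π-acid to start ketenium chemistry of the siloxyalkyne.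

Step 15
Reactants: 25 tert-butyl{[(1S,4S)-4-[4-(benzyloxy)-5-methoxynaphthalen-1-yl]-5-[(triisopropylsilyl)oxy]-8-(trimethylsilyl)-1,2,3,4-tetrahydronaphthalen-1-yl]oxy}dimethylsilane
Product: 27 (1S,4S)-4-[4-(benzyloxy)-5-methoxynaphthalen-1-yl]-1,2,3,4-tetrahydronaphthalene-1,5-diol, via C8-silylated phenol diol 26 (not isolated)
Conditions: Bu4NF, THF, 0 °C → rt; aqueous work-up; then CF3CO2H (5 equiv), CH2Cl2, 0 °C
Reagents that add atoms: none
Why: Fluoride cleaves both O–Si bonds, and the crude 26 then undergoes ipso-protodesilylation, an electrophilic aromatic substitution strongly accelerated by the para hydroxyl and the flanking alkyl groups, so brief dilute acid should suffice. The benzylic alcohol should not ionise under these conditions because the C5 oxygen is meta to C8a and gives the C1 cation no resonance support.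

Step 16
Reactants: 27 (1S,4S)-4-[4-(benzyloxy)-5-methoxynaphthalen-1-yl]-1,2,3,4-tetrahydronaphthalene-1,5-diol
Product: 28 (1S,4S)-4-[4-(benzyloxy)-5-methoxynaphthalen-1-yl]-5-methoxy-1,2,3,4-tetrahydronaphthalen-1-ol
Conditions: MeI, K2CO3, acetone, 40 °C
Reagents that add atoms: iodomethane, CI
Why: Williamson methylation; carbonate deprotonates only the phenol, so the secondary alcohol stays free.

Step 17
Reactants: 28 (1S,4S)-4-[4-(benzyloxy)-5-methoxynaphthalen-1-yl]-5-methoxy-1,2,3,4-tetrahydronaphthalen-1-ol
Product: 29 (1S,4S)-4-(4-hydroxy-5-methoxynaphthalen-1-yl)-5-methoxy-1,2,3,4-tetrahydronaphthalen-1-ol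
Conditions: H2 (1 atm), Pd/C, EtOAc, rt
Reagents that add atoms: none
Why: Hydrogenolysis of an aryl benzyl ether; under neutral conditions at one atmosphere this cleavage should be much faster than loss of the benzylic C1–OH, and the reaction is stopped when 28 is consumed.

## Compound list

1 | naphthalene-1,8-diol | Oc1cccc2cccc(O)c12 | starting material
2 | 8-methoxynaphthalen-1-ol | COc1cccc2cccc(O)c12 | intermediate
3 | 4-bromo-8-methoxynaphthalen-1-ol | COc1cccc2c(Br)ccc(O)c12 | intermediate
4 | 1-(benzyloxy)-4-bromo-8-methoxynaphthalene | COc1cccc2c(Br)ccc(OCc3ccccc3)c12 | intermediate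
5 | (2-ethoxy-2-oxoethyl)zinc bromide | CCOC(=O)C[Zn]Br | starting material
6 | ethyl 2-[4-(benzyloxy)-5-methoxynaphthalen-1-yl]acetate | CCOC(=O)Cc1ccc(OCc2ccccc2)c2c(OC)cccc12 | intermediate
7 | 2-[4-(benzyloxy)-5-methoxynaphthalen-1-yl]acetic acid | OC(=O)Cc1ccc(OCc2ccccc2)c2c(OC)cccc12 | intermediate
8 | (S)-4-benzyloxazolidin-2-one | O=C1N[C@@H](Cc2ccccc2)CO1 | starting material
9 | 2-[4-(benzyloxy)-5-methoxynaphthalen-1-yl]acetic pivalic anhydride | CC(C)(C)C(=O)OC(=O)Cc1ccc(OCc2ccccc2)c2c(OC)cccc12 | intermediate
10 | (S)-4-benzyl-3-{2-[4-(benzyloxy)-5-methoxynaphthalen-1-yl]acetyl}oxazolidin-2-one | O=C(Cc1ccc(OCc2ccccc2)c2c(OC)cccc12)N1[C@@H](Cc2ccccc2)COC1=O | intermediate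
11 | ethynyltrimethylsilane | C#C[Si](C)(C)C | starting material
12 | acrolein | C=CC=O | starting material
13 | lithium (trimethylsilyl)acetylide | [Li+].[C-]#C[Si](C)(C)C | intermediate
14 | 5-(trimethylsilyl)pent-1-en-4-yn-3-ol (racemic) | C=CC(O)C#C[Si](C)(C)C | intermediate
15 | 5-(trimethylsilyl)pent-1-en-4-yn-3-one | C=CC(=O)C#C[Si](C)(C)C | intermediate
16 | trichlorotitanium (Z)-enolate of 10 | Cl[Ti](Cl)(Cl)O/C(=C\c1ccc(OCc2ccccc2)c2c(OC)cccc12)N1[C@@H](Cc2ccccc2)COC1=O | intermediate
17 | (S)-4-benzyl-3-{(2S)-2-[4-(benzyloxy)-5-methoxynaphthalen-1-yl]-5-oxo-7-(trimethylsilyl)hept-6-ynoyl}oxazolidin-2-one | O=C([C@@H](CCC(=O)C#C[Si](C)(C)C)c1ccc(OCc2ccccc2)c2c(OC)cccc12)N1[C@@H](Cc2ccccc2)COC1=O | intermediate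
18 | (S)-4-benzyl-3-{(2S,5S)-2-[4-(benzyloxy)-5-methoxynaphthalen-1-yl]-5-hydroxy-7-(trimethylsilyl)hept-6-ynoyl}oxazolidin-2-one | O=C([C@@H](CC[C@H](O)C#C[Si](C)(C)C)c1ccc(OCc2ccccc2)c2c(OC)cccc12)N1[C@@H](Cc2ccccc2)COC1=O | intermediate
19 | (S)-4-benzyl-3-{(2S,5S)-2-[4-(benzyloxy)-5-methoxynaphthalen-1-yl]-5-[(tert-butyldimethylsilyl)oxy]-7-(trimethylsilyl)hept-6-ynoyl}oxazolidin-2-one | O=C([C@@H](CC[C@H](O[Si](C)(C)C(C)(C)C)C#C[Si](C)(C)C)c1ccc(OCc2ccccc2)c2c(OC)cccc12)N1[C@@H](Cc2ccccc2)COC1=O | intermediate
20 | ethyl (2S,5S)-2-[4-(benzyloxy)-5-methoxynaphthalen-1-yl]-5-[(tert-butyldimethylsilyl)oxy]-7-(trimethylsilyl)hept-6-ynoate | CCOC(=O)[C@@H](CC[C@H](O[Si](C)(C)C(C)(C)C)C#C[Si](C)(C)C)c1ccc(OCc2ccccc2)c2c(OC)cccc12 | intermediate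
21 | (3S,6S)-3-[4-(benzyloxy)-5-methoxynaphthalen-1-yl]-1,1-dibromo-6-[(tert-butyldimethylsilyl)oxy]-8-(trimethylsilyl)oct-7-yn-2-one | BrC(Br)C(=O)[C@@H](CC[C@H](O[Si](C)(C)C(C)(C)C)C#C[Si](C)(C)C)c1ccc(OCc2ccccc2)c2c(OC)cccc12 | intermediate
22 | lithium (3S,6S)-3-[4-(benzyloxy)-5-methoxynaphthalen-1-yl]-6-[(tert-butyldimethylsilyl)oxy]-8-(trimethylsilyl)octa-1,7-diyn-1-olate | [Li+].[O-]C#C[C@@H](CC[C@H](O[Si](C)(C)C(C)(C)C)C#C[Si](C)(C)C)c1ccc(OCc2ccccc2)c2c(OC)cccc12 | intermediate
23 | triisopropyl{[(3S,6S)-3-[4-(benzyloxy)-5-methoxynaphthalen-1-yl]-6-[(tert-butyldimethylsilyl)oxy]-8-(trimethylsilyl)octa-1,7-diyn-1-yl]oxy}silane | CC(C)[Si](OC#C[C@@H](CC[C@H](O[Si](C)(C)C(C)(C)C)C#C[Si](C)(C)C)c1ccc(OCc2ccccc2)c2c(OC)cccc12)(C(C)C)C(C)C | intermediate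
24 | acetylene | C#C | starting material
25 | tert-butyl{[(1S,4S)-4-[4-(benzyloxy)-5-methoxynaphthalen-1-yl]-5-[(triisopropylsilyl)oxy]-8-(trimethylsilyl)-1,2,3,4-tetrahydronaphthalen-1-yl]oxy}dimethylsilane | CC(C)[Si](Oc1ccc([Si](C)(C)C)c2c1[C@H](c1ccc(OCc3ccccc3)c3c(OC)cccc13)CC[C@@H]2O[Si](C)(C)C(C)(C)C)(C(C)C)C(C)C | intermediate
26 | (1S,4S)-4-[4-(benzyloxy)-5-methoxynaphthalen-1-yl]-8-(trimethylsilyl)-1,2,3,4-tetrahydronaphthalene-1,5-diol | Oc1ccc([Si](C)(C)C)c2c1[C@H](c1ccc(OCc3ccccc3)c3c(OC)cccc13)CC[C@@H]2O | intermediate
27 | (1S,4S)-4-[4-(benzyloxy)-5-methoxynaphthalen-1-yl]-1,2,3,4-tetrahydronaphthalene-1,5-diol | Oc1cccc2c1[C@H](c1ccc(OCc3ccccc3)c3c(OC)cccc13)CC[C@@H]2O | intermediate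
28 | (1S,4S)-4-[4-(benzyloxy)-5-methoxynaphthalen-1-yl]-5-methoxy-1,2,3,4-tetrahydronaphthalen-1-ol | COc1cccc2c1[C@H](c1ccc(OCc3ccccc3)c3c(OC)cccc13)CC[C@@H]2O | intermediate
29 | (1S,4S)-4-(4-hydroxy-5-methoxynaphthalen-1-yl)-5-methoxy-1,2,3,4-tetrahydronaphthalen-1-ol | COc1cccc2c1[C@H](c1ccc(O)c3c(OC)cccc13)CC[C@@H]2O | target

## Step count and least certain steps

Total step count: 17. Longest linear sequence: 15 steps (steps 1–6 and 9–17, from 1). Steps 7 and 8 are the side branch to 15.

**Step 14 (key step, proposed new method).** The oxidative coupling may be slow, because both alkyne termini carry substituents and the tether closes a six-membered ring. Acetylene oligomerisation, or thermal or metal-induced rearrangement of the silyl ynol ether (1,3-silyl shift to a silylketene), could then outrun ring formation.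

Fallback with known chemistry: the C5 oxygen is introduced through boron instead of an ynol ether. The fallback sets out from ester 20 and returns at 27.
- 20 is reduced with i-Bu2AlH at −78 °C to the hept-6-ynal F1, which is used crude because its α-aryl centre is labile.
- Ramirez olefination (CBr4, PPh3) gives the 1,1-dibromoalkene F2.
- Corey–Fuchs treatment with n-BuLi and trapping of the acetylide with 2-isopropoxy-4,4,5,5-tetramethyl-1,3,2-dioxaborolane gives the alkynyl pinacolboronate F3.
- CpCo(CO)2-mediated cocyclisation of F3 with acetylene (toluene, light, reflux) gives the arylboronate F4. Alkynylboronates and alkynylsilanes are both established partners in this reaction class.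
- Oxidation with NaBO3·4H2O gives the phenol F5.
- The conditions of step 15 convert F5 into 27.

**Step 13.** Two competing deprotonations threaten this step. The carbenoid or the lithium amide may remove the acidic α-aryl proton of 20 instead of adding to the carbonyl; this costs material as enolate but does not racemise what goes on. The excess n-BuLi may metalate the propargylic silyl ether carbon or the benzylic ether.

Fallback: the ynolate is made by acetylide oxidation instead of ester homologation. The fallback sets out from 20 and returns at 23.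
- 20 is taken through the hept-6-ynal F1 and the 1,1-dibromoalkene F2 as described above.
- n-BuLi (2 equiv, −78 °C) and a proton quench give the terminal diyne F6.
- Deprotonation with LiN(SiMe3)2, oxidation of the lithium acetylide with LiOOt-Bu and trapping with i-Pr3SiOTf return 23. No alkyllithium is present at the ynolate stage.

**Step 9.** The Lewis acid may polymerise the cross-conjugated enynone or add chloride to it, and facial selectivity erodes if the enolate is not fully chelated.

Fallback: a robust acceptor is used and the alkyne is attached afterwards. The fallback sets out from 10 and returns at 17.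
- The same titanium enolate adds to tert-butyl acrylate to give the tert-butyl pentanoate F7.
- CF3CO2H gives the pentanoic acid F8.
- (COCl)2 gives the acid chloride F9, which is not isolated.
- Acyl Sonogashira coupling of F9 with 11 (PdCl2(PPh3)2, CuI, Et3N) returns 17.

**Step 15.** The acid needed for protodesilylation may ionise the free benzylic alcohol, with epimerisation at C1 or elimination, or the ipso substitution may stay incomplete.

Fallback: the C-silyl group is removed before the ring is made. The fallback sets out from 23 and returns at 27.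
- K2CO3 in MeOH/THF at 0 °C should give the terminal diyne F10. The unhindered C–SiMe3 is expected to react before the shielded O–Si(i-Pr)3, but this selectivity is the weak point of the variant.
- Cyclotrimerisation of F10 with acetylene under the conditions of step 14 gives the tetralin F11, which carries no silicon on C8.
- Bu4NF alone then gives 27, with no acid treatment.

## Further compounds

F1 | step 14 | (2S,5S)-2-[4-(benzyloxy)-5-methoxynaphthalen-1-yl]-5-[(tert-butyldimethylsilyl)oxy]-7-(trimethylsilyl)hept-6-ynal | O=C[C@@H](CC[C@H](O[Si](C)(C)C(C)(C)C)C#C[Si](C)(C)C)c1ccc(OCc2ccccc2)c2c(OC)cccc12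
F2 | step 14 | {[(3R,6S)-3-[4-(benzyloxy)-5-methoxynaphthalen-1-yl]-1,1-dibromo-8-(trimethylsilyl)oct-1-en-7-yn-6-yl]oxy}(tert-butyl)dimethylsilane | BrC(Br)=C[C@@H](CC[C@H](O[Si](C)(C)C(C)(C)C)C#C[Si](C)(C)C)c1ccc(OCc2ccccc2)c2c(OC)cccc12
F3 | step 14 | tert-butyl{[(3S,6R)-6-[4-(benzyloxy)-5-methoxynaphthalen-1-yl]-8-(4,4,5,5-tetramethyl-1,3,2-dioxaborolan-2-yl)-1-(trimethylsilyl)octa-1,7-diyn-3-yl]oxy}dimethylsilane | CC1(C)OB(OC1(C)C)C#C[C@@H](CC[C@H](O[Si](C)(C)C(C)(C)C)C#C[Si](C)(C)C)c1ccc(OCc2ccccc2)c2c(OC)cccc12
F4 | step 14 | tert-butyl{[(1S,4S)-4-[4-(benzyloxy)-5-methoxynaphthalen-1-yl]-5-(4,4,5,5-tetramethyl-1,3,2-dioxaborolan-2-yl)-8-(trimethylsilyl)-1,2,3,4-tetrahydronaphthalen-1-yl]oxy}dimethylsilane | CC1(C)OB(OC1(C)C)c1ccc([Si](C)(C)C)c2c1[C@H](c1ccc(OCc3ccccc3)c3c(OC)cccc13)CC[C@@H]2O[Si](C)(C)C(C)(C)C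
F5 | step 14 | (5S,8S)-8-[4-(benzyloxy)-5-methoxynaphthalen-1-yl]-5-[(tert-butyldimethylsilyl)oxy]-4-(trimethylsilyl)-5,6,7,8-tetrahydronaphthalen-1-ol | Oc1ccc([Si](C)(C)C)c2c1[C@H](c1ccc(OCc3ccccc3)c3c(OC)cccc13)CC[C@@H]2O[Si](C)(C)C(C)(C)C
F6 | step 13 | tert-butyl{[(3S,6R)-6-[4-(benzyloxy)-5-methoxynaphthalen-1-yl]-1-(trimethylsilyl)octa-1,7-diyn-3-yl]oxy}dimethylsilane | C#C[C@@H](CC[C@H](O[Si](C)(C)C(C)(C)C)C#C[Si](C)(C)C)c1ccc(OCc2ccccc2)c2c(OC)cccc12
F7 | step 9 | tert-butyl (4S)-5-[(S)-4-benzyl-2-oxooxazolidin-3-yl]-4-[4-(benzyloxy)-5-methoxynaphthalen-1-yl]-5-oxopentanoate | CC(C)(C)OC(=O)CC[C@H](C(=O)N1[C@@H](Cc2ccccc2)COC1=O)c1ccc(OCc2ccccc2)c2c(OC)cccc12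
F8 | step 9 | (4S)-5-[(S)-4-benzyl-2-oxooxazolidin-3-yl]-4-[4-(benzyloxy)-5-methoxynaphthalen-1-yl]-5-oxopentanoic acid | OC(=O)CC[C@H](C(=O)N1[C@@H](Cc2ccccc2)COC1=O)c1ccc(OCc2ccccc2)c2c(OC)cccc12
F9 | step 9 | (4S)-5-[(S)-4-benzyl-2-oxooxazolidin-3-yl]-4-[4-(benzyloxy)-5-methoxynaphthalen-1-yl]-5-oxopentanoyl chloride | ClC(=O)CC[C@H](C(=O)N1[C@@H](Cc2ccccc2)COC1=O)c1ccc(OCc2ccccc2)c2c(OC)cccc12
F10 | step 15 | triisopropyl{[(3S,6S)-3-[4-(benzyloxy)-5-methoxynaphthalen-1-yl]-6-[(tert-butyldimethylsilyl)oxy]octa-1,7-diyn-1-yl]oxy}silane | CC(C)[Si](OC#C[C@H](c1ccc(OCc2ccccc2)c2c(OC)cccc12)CC[C@@H](C#C)O[Si](C)(C)C(C)(C)C)(C(C)C)C(C)C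
F11 | step 15 | tert-butyl{[(1S,4S)-4-[4-(benzyloxy)-5-methoxynaphthalen-1-yl]-5-[(triisopropylsilyl)oxy]-1,2,3,4-tetrahydronaphthalen-1-yl]oxy}dimethylsilane | CC(C)[Si](Oc1cccc2c1[C@H](c1ccc(OCc3ccccc3)c3c(OC)cccc13)CC[C@@H]2O[Si](C)(C)C(C)(C)C)(C(C)C)C(C)C
A1 | alternative 1 | 3-methoxybenzyne (1,2-didehydro-3-methoxybenzene) | COC1=CC=CC#C1
A2 | alternative 1 | tert-butyl({5-[(1R,4S)-4-[(tert-butyldimethylsilyl)oxy]-8-methoxy-1,2,3,4-tetrahydronaphthalen-1-yl]furan-2-yl}oxy)dimethylsilane | COc1cccc2c1[C@H](c1ccc(O[Si](C)(C)C(C)(C)C)o1)CC[C@@H]2O[Si](C)(C)C(C)(C)C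
A3 | alternative 1 | 4-{cis-4-[(tert-butyldimethylsilyl)oxy]-8-methoxy-1,2,3,4-tetrahydronaphthalen-1-yl}-4-hydroxy-8-methoxynaphthalen-1(4H)-one (quinol carbon unassigned) | COc1cccc2c1[C@H](C1(O)C=CC(=O)c3c(OC)cccc31)CC[C@@H]2O[Si](C)(C)C(C)(C)C
A4 | alternative 2 | 4-(benzyloxy)-1-[(1S)-1-(2-bromo-6-methoxyphenyl)-4,4-diethoxybut-2-yn-1-yl]-5-methoxynaphthalene | COc1cccc(Br)c1[C@H](c1ccc(OCc2ccccc2)c2c(OC)cccc12)C#CC(OCC)OCC
A5 | alternative 3 | 2-{[4-(benzyloxy)-5-methoxynaphthalen-1-yl]methyl}-3-methoxybenzaldehyde | COc1cccc(C=O)c1Cc1ccc(OCc2ccccc2)c2c(OC)cccc12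
A6 | alternative 3 | methyl (1S,2S,4S)-4-[4-(benzyloxy)-5-methoxynaphthalen-1-yl]-1-hydroxy-5-methoxy-1,2,3,4-tetrahydronaphthalene-2-carboxylate | COc1cccc2c1[C@H](c1ccc(OCc3ccccc3)c3c(OC)cccc13)C[C@H](C(=O)OC)[C@@H]2O
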